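## Retrosynthetic overview

1. The sulfates go on late. Target ⇐ its disodium salt ⇐ hepta‑O‑benzyl terphenyl‑diol (O‑sulfation, then global hydrogenolysis). The two free OH groups are unmasked from MOM ethers.
2. Central ring B ⇐ a 4‑benzyloxy‑2‑pyranone, by alkoxide ring opening and Dieckmann‑type Claisen re‑closure. The pyranone ⇐ a 1,3‑diarylacetone + malonyl dichloride.
3. 1,3‑Diarylacetone ⇐ β‑keto ester ⇐ intermolecular Claisen condensation of two molecules of one arylacetic ester. This is the key C–C bond, joining the ring A fragment to the ring C fragment.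
4. Arylacetic ester ⇐ 2‑allyl‑3,5‑bis(benzyloxy)phenol (oxidative cleavage) ⇐ aromatic Claisen rearrangement, which singles out the oxygen that will carry the sulfate ⇐ phloroglucinol + allyl bromide.
5. Ring order: rings A and C come intact from phloroglucinol. The pyranone ring is built next and is transposed into carbocyclic ring B last.

Assumption: the SMILES has no stereodescriptor and the molecule has no stereocentre, so the two hindered biaryl axes are left unassigned and the compound is made as drawn, with any slowly interconverting atropisomers carried as a mixture.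

Abbreviations: Bn = CH2Ph; MOM = CH2OCH3; Ar = 2,4‑bis(benzyloxy)‑6‑(methoxymethoxy)phenyl.

## Route

Step 1
Reactants: 1 phloroglucinol
Product: 2 1,3,5-tris(benzyloxy)benzene
Conditions: BnBr (3.6 equiv), K2CO3 (4.5 equiv), DMF, 25→60 °C
Reagents that add atoms: benzyl bromide, BrCc1ccccc1
Why: Williamson ether synthesis in a dipolar aprotic solvent favours O‑ over C‑benzylation, and the crystalline triether is easily freed of C‑alkylated side products.

Step 2
Reactants: 2 1,3,5-tris(benzyloxy)benzene
Product: 3 3,5-bis(benzyloxy)phenol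
Conditions: NaSEt (1.3 equiv), DMF, 130 °C; then 1 M HCl
Reagents that add atoms: none
Why: SN2 debenzylation by thiolate stops after one ether because the phenoxide formed makes the remaining aryloxide leaving groups much poorer.

Step 3
Reactants: 3 3,5-bis(benzyloxy)phenol; 4 allyl bromide
Product: 5 1-(allyloxy)-3,5-bis(benzyloxy)benzene
Conditions: K2CO3, acetone, reflux
Reagents that add atoms: none
Why: Williamson ether synthesis of the only free phenol with a reactive allylic halide.

Step 4
Reactants: 5 1-(allyloxy)-3,5-bis(benzyloxy)benzene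
Product: 7 2-allyl-3,5-bis(benzyloxy)phenol, via ortho-allyl cyclohexadienone 6 (not isolated)
Conditions: PhNEt2, 200 °C, Ar
Reagents that add atoms: none
Why: Aromatic Claisen rearrangement ([3,3]‑sigmatropic shift, then tautomerisation) gives one product because both ortho positions are equivalent, and it frees exactly the ortho oxygen that will later carry the sulfate.

Step 5
Reactants: 7 2-allyl-3,5-bis(benzyloxy)phenol
Product: 8 2-allyl-1,5-bis(benzyloxy)-3-(methoxymethoxy)benzene
Conditions: NaH, MOMCl, DMF, 0 °C→rt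
Reagents that add atoms: chloromethyl methyl ether, COCCl
Why: O‑alkylation of the sodium phenoxide with a very reactive α‑chloro ether installs a base‑stable acetal that is orthogonal to the benzyl ethers.

Step 6
Reactants: 8 2-allyl-1,5-bis(benzyloxy)-3-(methoxymethoxy)benzene
Product: 10 2-Ar-acetaldehyde, via vicinal diol 9 (not isolated)
Conditions: OsO4 (2 mol %), NaIO4 (4 equiv), 2,6-lutidine, dioxane/H2O 3:1, rt
Reagents that add atoms: osmium tetroxide, O=[Os](=O)(=O)=O (oxygen carrier); sodium periodate, [Na+].[O-]I(=O)(=O)=O (refills it and cleaves the diol)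
Why: Lemieux–Johnson oxidative cleavage attacks only the terminal alkene, and the lutidine buffer keeps the MOM acetal and the enolisable aldehyde intact.

Step 7
Reactants: 10 2-Ar-acetaldehyde
Product: 11 2-Ar-acetic acid
Conditions: NaClO2, NaH2PO4, 2-methyl-2-butene (20 equiv), t-BuOH/THF/H2O, 0 °C→rt
Reagents that add atoms: sodium chlorite, [Na+].[O-]Cl=O
Why: Pinnick oxidation is selective for the aldehyde at about pH 4–5, and the large excess of alkene scavenger removes HOCl before it can chlorinate the electron‑rich ring.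

Step 8
Reactants: 11 2-Ar-acetic acid
Product: 12 methyl 2-Ar-acetate
Conditions: MeI, K2CO3, DMF, rt
Reagents that add atoms: iodomethane, CI
Why: SN2 alkylation of the carboxylate esterifies without acid, so the MOM group is untouched.

Step 9
Reactants: 12 methyl 2-Ar-acetate (two molecules)
Product: 13 methyl 2,4-bis(Ar)-3-oxobutanoate (racemic at C-2, keto/enol mixture)
Conditions: NaH (1.1 equiv per 12), MeOH (cat.), THF, reflux; aq NaH2PO4 quench
Reagents that add atoms: none
Why: In this intermolecular Claisen condensation the enolate of one ester molecule acylates at the carbonyl of a second, proton transfers are degenerate because both partners are the same ester, irreversible deprotonation of the doubly activated C‑2–H with loss of H2 drives the equilibrium, and the racemic C‑2 centre is erased in step 10.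

Step 10
Reactants: 13 methyl 2,4-bis(Ar)-3-oxobutanoate
Product: 14 1,3-bis(Ar)propan-2-one
Conditions: LiCl, H2O, DMSO, 130 °C
Reagents that add atoms: none
Why: Krapcho dealkoxycarbonylation removes the β‑keto ester carbon under neutral conditions that spare the benzyl and MOM ethers and avoid retro‑Claisen cleavage.

Step 11
Reactants: 14 1,3-bis(Ar)propan-2-one
Product: 15 2-(trimethylsilyloxy)-1,3-bis(Ar)prop-1-ene (E/Z mixture, geometry lost in step 12)
Conditions: LiN(SiMe3)2, THF, −78 °C; Me3SiCl, −78→0 °C; pentane, filter, use crude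
Reagents that add atoms: chlorotrimethylsilane, C[Si](C)(C)Cl
Why: Deprotonation of the symmetrical benzylic ketone can give only one constitutional enolate, and hard O‑silylation traps it as the silyl enol ether.

Step 12
Reactants: 15 2-(trimethylsilyloxy)-1,3-bis(Ar)prop-1-ene; 16 malonyl dichloride
Product: 18 4-hydroxy-5-Ar-6-(Ar-methyl)-2H-pyran-2-one, via dioxohexanoyl chloride 17 (not isolated)
Conditions: 16 (1.05 equiv), 2,6-di-tert-butyl-4-methylpyridine (1.2 equiv), CH2Cl2/Et2O, −78→0 °C
Reagents that add atoms: none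
Why: Lewis‑acid‑free C‑acylation of the silyl enol ether by the bis(acid chloride) followed by enol O‑acylation (lactonisation) gives the 4‑hydroxy‑2‑pyranone whichever acylation comes first, while the hindered base traps HCl away from the MOM groups.

Step 13
Reactants: 18 4-hydroxy-5-Ar-6-(Ar-methyl)-2H-pyran-2-one
Product: 19 4-(benzyloxy)-5-Ar-6-(Ar-methyl)-2H-pyran-2-one
Conditions: BnOH, PPh3, DIAD, THF, 0 °C→rt
Reagents that add atoms: benzyl alcohol, OCc1ccccc1
Why: Mitsunobu reaction of the acidic vinylogous acid (pKa about 5) alkylates the 4‑oxygen cleanly and avoids the C‑3 alkylation seen with benzyl halide and base.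

Step 14
Reactants: 19 4-(benzyloxy)-5-Ar-6-(Ar-methyl)-2H-pyran-2-one
Product: 21 5-(benzyloxy)-2,4-bis(Ar)benzene-1,3-diol, via ring-opened benzyl ester 20 (not isolated)
Conditions: NaH/BnOH (→ NaOCH2Ph, 4 equiv), THF/BnOH, 100 °C, sealed, Ar; aq NaH2PO4 quench
Reagents that add atoms: benzyl alcohol (as NaOCH2Ph), OCc1ccccc1 (its benzyloxy group sits only in intermediate 20 and leaves again on ring closure)
Why: Benzyloxide opens the lactone (any exchange at the vinylogous OBn is degenerate) to the 2E keto ester whose two arms are held cis, the benzylic ketone enolate then attacks the ester in a Dieckmann‑type intramolecular Claisen condensation, and tautomerisation to the aromatic resorcinolate makes the isomerisation irreversible.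

Step 15
Reactants: 21 5-(benzyloxy)-2,4-bis(Ar)benzene-1,3-diol
Product: 22 1,3,5-tris(benzyloxy)-2,4-bis(Ar)benzene
Conditions: NaH, BnBr (excess), n-Bu4NI (cat.), DMF, 0→50 °C
Reagents that add atoms: benzyl bromide, BrCc1ccccc1
Why: Williamson ether synthesis with in‑situ benzyl iodide caps both ring B phenols, including the one flanked by two aryl groups, as ethers that, unlike esters, cannot migrate to the neighbouring ring A or ring C oxygens.

Step 16
Reactants: 22 1,3,5-tris(benzyloxy)-2,4-bis(Ar)benzene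
Product: 23 1,3,5-tris(benzyloxy)-2,4-bis[2,4-bis(benzyloxy)-6-hydroxyphenyl]benzene
Conditions: HCl (cat., conc. aq), MeOH/THF 1:1, 45 °C
Reagents that add atoms: none
Why: Acid‑catalysed transacetalisation to methanol removes only the two MOM groups, and the solvent captures the C1 fragment as dimethoxymethane before it can alkylate the electron‑rich rings.

Step 17
Reactants: 23 1,3,5-tris(benzyloxy)-2,4-bis[2,4-bis(benzyloxy)-6-hydroxyphenyl]benzene
Product: 24 disodium salt of the bis(sulfate) of 23
Conditions: SO3·pyridine (8 equiv), pyridine, 45 °C; aq NaHCO3; Sephadex LH-20 (MeOH/CH2Cl2)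
Reagents that add atoms: sulfur trioxide–pyridine complex, [O-]S(=O)(=O)[n+]1ccccc1; sodium hydrogen carbonate, [Na+].OC([O-])=O
Why: O‑sulfation with a mild SO3–amine complex can only hit the two free phenols, so the sulfate positions are fixed by the protecting‑group pattern.

Step 18
Reactants: 24 disodium salt of the bis(sulfate) of 23
Product: 25 disodium salt of the target
Conditions: H2 (3 bar), Pd/C (10 wt % Pd), NaHCO3 (trace), MeOH/THF/H2O, rt
Reagents that add atoms: none
Why: Catalytic hydrogenolysis cleaves all seven benzyl ethers under neutral conditions in which aryl sulfate monoester salts are stable.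

Step 19
Reactants: 25 disodium salt of the target
Product: 26 target, free bis(hydrogen sulfate)
Conditions: Dowex 50WX8 (H+ form), H2O, 4 °C; freeze-dry at once, store cold (25 is the storage form)
Reagents that add atoms: none
Why: Cation exchange on a strong‑acid resin replaces Na+ by H+ without adding a soluble acid, and cold, fast handling limits autocatalytic loss of sulfate.

## Compound list

1 | phloroglucinol | Oc1cc(O)cc(O)c1 | starting material
2 | 1,3,5-tris(benzyloxy)benzene | c1ccccc1COc1cc(OCc2ccccc2)cc(OCc2ccccc2)c1 | intermediate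
3 | 3,5-bis(benzyloxy)phenol | Oc1cc(OCc2ccccc2)cc(OCc2ccccc2)c1 | intermediate
4 | allyl bromide | C=CCBr | starting material
5 | 1-(allyloxy)-3,5-bis(benzyloxy)benzene | C=CCOc1cc(OCc2ccccc2)cc(OCc2ccccc2)c1 | intermediate
6 | 6-allyl-3,5-bis(benzyloxy)cyclohexa-2,4-dien-1-one (racemic, not isolated) | O=C1C=C(OCc2ccccc2)C=C(OCc2ccccc2)C1CC=C | intermediate
7 | 2-allyl-3,5-bis(benzyloxy)phenol | C=CCc1c(O)cc(OCc2ccccc2)cc1OCc1ccccc1 | intermediate
8 | 2-allyl-1,5-bis(benzyloxy)-3-(methoxymethoxy)benzene | C=CCc1c(OCOC)cc(OCc2ccccc2)cc1OCc1ccccc1 | intermediate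
9 | 3-Ar-propane-1,2-diol (racemic, not isolated) | OCC(O)Cc1c(OCOC)cc(OCc2ccccc2)cc1OCc1ccccc1 | intermediate
10 | 2-Ar-acetaldehyde | O=CCc1c(OCOC)cc(OCc2ccccc2)cc1OCc1ccccc1 | intermediate
11 | 2-Ar-acetic acid | OC(=O)Cc1c(OCOC)cc(OCc2ccccc2)cc1OCc1ccccc1 | intermediate
12 | methyl 2-Ar-acetate | COC(=O)Cc1c(OCOC)cc(OCc2ccccc2)cc1OCc1ccccc1 | intermediate
13 | methyl 2,4-bis(Ar)-3-oxobutanoate (racemic) | COC(=O)C(c1c(OCOC)cc(OCc2ccccc2)cc1OCc1ccccc1)C(=O)Cc1c(OCOC)cc(OCc2ccccc2)cc1OCc1ccccc1 | intermediate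
14 | 1,3-bis(Ar)propan-2-one | O=C(Cc1c(OCOC)cc(OCc2ccccc2)cc1OCc1ccccc1)Cc1c(OCOC)cc(OCc2ccccc2)cc1OCc1ccccc1 | intermediate
15 | 2-(trimethylsilyloxy)-1,3-bis(Ar)prop-1-ene (E/Z mixture) | C[Si](C)(C)OC(=Cc1c(OCOC)cc(OCc2ccccc2)cc1OCc1ccccc1)Cc1c(OCOC)cc(OCc2ccccc2)cc1OCc1ccccc1 | intermediate
16 | malonyl dichloride | O=C(Cl)CC(=O)Cl | starting material
17 | 4,6-bis(Ar)-3,5-dioxohexanoyl chloride (racemic, not isolated) | O=C(Cl)CC(=O)C(c1c(OCOC)cc(OCc2ccccc2)cc1OCc1ccccc1)C(=O)Cc1c(OCOC)cc(OCc2ccccc2)cc1OCc1ccccc1 | intermediate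
18 | 4-hydroxy-5-Ar-6-(Ar-methyl)-2H-pyran-2-one | O=C1C=C(O)C(c2c(OCOC)cc(OCc3ccccc3)cc2OCc2ccccc2)=C(Cc2c(OCOC)cc(OCc3ccccc3)cc2OCc2ccccc2)O1 | intermediate
19 | 4-(benzyloxy)-5-Ar-6-(Ar-methyl)-2H-pyran-2-one | O=C1C=C(OCc2ccccc2)C(c2c(OCOC)cc(OCc3ccccc3)cc2OCc2ccccc2)=C(Cc2c(OCOC)cc(OCc3ccccc3)cc2OCc2ccccc2)O1 | intermediate
20 | benzyl (2E)-3-(benzyloxy)-4,6-bis(Ar)-5-oxohex-2-enoate (racemic at C-4, not isolated) | O=C(OCc1ccccc1)/C=C(/OCc1ccccc1)\C(c1c(OCOC)cc(OCc2ccccc2)cc1OCc1ccccc1)C(=O)Cc1c(OCOC)cc(OCc2ccccc2)cc1OCc1ccccc1 | intermediate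
21 | 5-(benzyloxy)-2,4-bis(Ar)benzene-1,3-diol (axes unassigned) | Oc1cc(OCc2ccccc2)c(-c2c(OCOC)cc(OCc3ccccc3)cc2OCc2ccccc2)c(O)c1-c1c(OCOC)cc(OCc2ccccc2)cc1OCc1ccccc1 | intermediate
22 | 1,3,5-tris(benzyloxy)-2,4-bis(Ar)benzene (axes unassigned) | c1ccccc1COc1cc(OCc2ccccc2)c(-c2c(OCOC)cc(OCc3ccccc3)cc2OCc2ccccc2)c(OCc2ccccc2)c1-c1c(OCOC)cc(OCc2ccccc2)cc1OCc1ccccc1 | intermediate
23 | 1,3,5-tris(benzyloxy)-2,4-bis[2,4-bis(benzyloxy)-6-hydroxyphenyl]benzene (axes unassigned) | c1ccccc1COc1cc(OCc2ccccc2)c(-c2c(O)cc(OCc3ccccc3)cc2OCc2ccccc2)c(OCc2ccccc2)c1-c1c(O)cc(OCc2ccccc2)cc1OCc1ccccc1 | intermediate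
24 | disodium 1,3,5-tris(benzyloxy)-2,4-bis[2,4-bis(benzyloxy)-6-(sulfonatooxy)phenyl]benzene (axes unassigned) | [Na+].[Na+].c1ccccc1COc1cc(OCc2ccccc2)c(-c2c(OS(=O)(=O)[O-])cc(OCc3ccccc3)cc2OCc2ccccc2)c(OCc2ccccc2)c1-c1c(OS(=O)(=O)[O-])cc(OCc2ccccc2)cc1OCc1ccccc1 | intermediate
25 | disodium salt of the target (axes unassigned) | [Na+].[Na+].[O-]S(=O)(=O)Oc1cc(O)cc(O)c1-c1c(O)cc(O)c(-c2c(O)cc(O)cc2OS(=O)(=O)[O-])c1O | intermediate
26 | 2,4-bis[2,4-dihydroxy-6-(sulfooxy)phenyl]benzene-1,3,5-triol, CNP0320583.0 (no stereodescriptor) | O=S(=O)(O)Oc1cc(O)cc(O)c1-c1c(O)cc(O)c(-c2c(O)cc(O)cc2OS(=O)(=O)O)c1O | target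

## Step count

Total step count: 19.
Longest linear sequence: 19. The route is linear, and step 9 joins two molecules of the same ester 12.

## Steps most likely to fail

**Step 9 (Claisen condensation of the di‑ortho‑substituted arylacetate).** Both the enolate carbon and the ester carbonyl are shielded, so conversion may stall.

The fallback sets out from acid 11 and comes back at ketone 14. Half of 11 is activated with 1,1'‑carbonyldiimidazole (THF, rt) as 1‑(Ar‑acetyl)imidazole F1. The other half is doubly deprotonated with i‑PrMgCl (2.1 equiv, THF, 0→40 °C) and acylated in the same flask by the much more electrophilic F1.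

The resulting 2,4‑bis(Ar)‑3‑oxobutanoic acid F2 loses CO2 on buffered work‑up and gentle warming. This decarboxylative Claisen condensation gives 14 directly and makes steps 8–10 unnecessary.

**Step 12 (malonyl dichloride annulation).** The risks are HCl‑induced loss of MOM, acylation of the very electron‑rich arenes, and slow attack at the hindered enol carbon.

The fallback sets out from ester 12 and comes back at pyranone 18, using only basic conditions. A crossed Claisen condensation of 12 with LiCH2CO2Me (methyl acetate, LiN(i‑Pr)2, THF, −78→0 °C) gives methyl 4‑Ar‑3‑oxobutanoate F3.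

Double deprotonation of F3 (NaH, then n‑BuLi, THF, 0 °C) and acylation at the benzylic γ‑carbon with a second portion of 12 gives methyl 4,6‑bis(Ar)‑3,5‑dioxohexanoate F4. DBU in toluene at 80 °C then lactonises F4 to 18.

**Step 14 (pyranone‑to‑resorcinol isomerisation).** The ring‑opened ester rests as a delocalised anion. Re‑closure through oxygen to 19, or retro‑Claisen cleavage, may therefore win over C‑acylation.

The fallback sets out from hydroxypyranone 18 and comes back at 22. Compound 18 is heated with Mg(OMe)2 in MeOH/THF (reflux to 100 °C, sealed). This opens it to the magnesium chelate of the open‑chain ester F4 named above. The chelate holds the chain as a folded complex with the ester still electrophilic, so the phloroglucinol‑type Claisen cyclisation of a polyketide chain can proceed to 2,4‑bis(Ar)benzene‑1,3,5‑triol F5.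

Exhaustive benzylation of F5 (BnBr, K2CO3, DMF, 50 °C) then gives 22, so steps 13–15 are replaced.

## Further compounds

F1 | step 9 | 1-(Ar-acetyl)imidazole | O=C(Cc1c(OCOC)cc(OCc2ccccc2)cc1OCc1ccccc1)n1ccnc1
F2 | step 9 | 2,4-bis(Ar)-3-oxobutanoic acid (racemic) | OC(=O)C(c1c(OCOC)cc(OCc2ccccc2)cc1OCc1ccccc1)C(=O)Cc1c(OCOC)cc(OCc2ccccc2)cc1OCc1ccccc1
F3 | step 12 | methyl 4-Ar-3-oxobutanoate | COC(=O)CC(=O)Cc1c(OCOC)cc(OCc2ccccc2)cc1OCc1ccccc1
F4 | step 12 | methyl 4,6-bis(Ar)-3,5-dioxohexanoate (racemic) | COC(=O)CC(=O)C(c1c(OCOC)cc(OCc2ccccc2)cc1OCc1ccccc1)C(=O)Cc1c(OCOC)cc(OCc2ccccc2)cc1OCc1ccccc1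
F5 | step 14 | 2,4-bis(Ar)benzene-1,3,5-triol | Oc1cc(O)c(-c2c(OCOC)cc(OCc3ccccc3)cc2OCc2ccccc2)c(O)c1-c1c(OCOC)cc(OCc2ccccc2)cc1OCc1ccccc1
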